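**Assumption:** locants C1–C15 follow germacrane numbering (lactone carbinol C6, ring-fusion carbon C7, free hydroxyl on C8, epoxyangelate on C9, acetate on C3, exocyclic methylene C13).

## Retrosynthetic overview

1. Target 26 ⇐ desilylation ⇐ ring-closing metathesis at C1=C10 of the acyclic diene lactone 24; the ten-membered carbocycle is the last ring formed.
2. 24 ⇐ Brown allylation and acetylation at C3 of Z-enal 22; the Z-C4=C5 olefin with C3 and C6 comes from 4-methylfuran-2(5H)-one.
3. The α-methylene-γ-lactone (second ring) ⇐ indium Barbier union (C6–C7) of lactol 19 with the (Z)-2-(bromomethyl)enoate 17, then lactonisation (C6–O).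
4. 17 ⇐ the key C9–O bond: palladium-catalysed 1,2-acyloxylation of the Sharpless vinyl epoxy alcohol 10 with epoxyangelic acid 5. This sets C9, installs the ester and leaves O8 as the only oxygen that later needs unmasking.
5. Ring order: oxirane of 5 (first) → γ-lactone → cyclodecadiene. Inputs: angelic acid, methacrolein, Ph3P=CHCO2Et, methyl propiolate, 4-methylfuran-2(5H)-one.

## Route

Step 1
Reactants: 1 angelic acid
Product: 2 (2Z)-2-methylbut-2-en-1-ol
Conditions: LiAlH4, Et2O, 0 °C → rt
Reagents that add atoms: none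
Why: LiAlH4 reduction of the acid to the allylic alcohol; the trisubstituted Z-olefin is not touched.

Step 2
Reactants: 2 (2Z)-2-methylbut-2-en-1-ol
Product: 3 [(2R,3S)-2,3-dimethyloxiran-2-yl]methanol
Conditions: Ti(OiPr)4 (10 mol%), D-(−)-diethyl tartrate (12 mol%), tBuOOH, 4 Å MS, CH2Cl2, −20 °C
Reagents that add atoms: tert-butyl hydroperoxide, CC(C)(C)OO
Why: Sharpless asymmetric epoxidation; D-(−)-tartrate delivers oxygen to the face that gives the (2R,3S) epoxide, which sets both stereocentres of the acyl part.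

Step 3
Reactants: 3 [(2R,3S)-2,3-dimethyloxiran-2-yl]methanol
Product: 5 (2S,3S)-2,3-dimethyloxirane-2-carboxylic acid, via epoxy aldehyde 4 (not isolated)
Conditions: TEMPO (cat.), PhI(OAc)2 (2.2 equiv), MeCN/H2O 1:1, 0 °C → rt; acid used fresh
Reagents that add atoms: water, O
Why: TEMPO/PhI(OAc)2 oxidation of the primary alcohol through the aldehyde hydrate under near-neutral conditions that leave the epoxide and both stereocentres intact (the C2 descriptor changes from R to S only through CIP ranking).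

Step 4
Reactants: 6 methacrolein; 7 ethyl (triphenylphosphoranylidene)acetate
Product: 8 ethyl (2E)-4-methylpenta-2,4-dienoate
Conditions: CH2Cl2, rt
Reagents that add atoms: none
Why: Wittig olefination with a stabilised ylide, which is E-selective.

Step 5
Reactants: 8 ethyl (2E)-4-methylpenta-2,4-dienoate
Product: 9 (2E)-4-methylpenta-2,4-dien-1-ol
Conditions: iBu2AlH (2.2 equiv), CH2Cl2, −78 °C
Reagents that add atoms: none
Why: 1,2-reduction of the dienoate to the allylic alcohol (DIBAL-H reduction).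

Step 6
Reactants: 9 (2E)-4-methylpenta-2,4-dien-1-ol
Product: 10 [(2S,3S)-3-(prop-1-en-2-yl)oxiran-2-yl]methanol
Conditions: Ti(OiPr)4 (5 mol%), L-(+)-diethyl tartrate (6 mol%), tBuOOH, 4 Å MS, CH2Cl2, −20 °C
Reagents that add atoms: tert-butyl hydroperoxide, CC(C)(C)OO
Why: Sharpless asymmetric epoxidation; the hydroxyl directs oxygen to the 2,3-olefin only and L-(+)-tartrate gives the (2S,3S) epoxide, which fixes C8.

Step 7
Reactants: 10 [(2S,3S)-3-(prop-1-en-2-yl)oxiran-2-yl]methanol; 5 (2S,3S)-2,3-dimethyloxirane-2-carboxylic acid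
Product: 11 (2S,3S)-1,2-dihydroxy-4-methylpent-4-en-3-yl (2S,3S)-2,3-dimethyloxirane-2-carboxylate
Conditions: 5 (1.05 equiv), Pd2(dba)3·CHCl3 (2.5 mol%), (R,R)-DACH-phenyl Trost ligand (7.5 mol%), Et3B (5 mol%), CH2Cl2, 0 °C → rt
Reagents that add atoms: none
Why: Proposed new method: zerovalent palladium ionises the vinyl epoxide with inversion to a π-allyl/alkoxide zwitterion, the acid protonates the alkoxide (or forms an acyloxyborate with it through Et3B), and the carboxylate held next to O8 attacks the proximal allyl terminus C9 anti to palladium, so the branched 9S ester forms by net retention with O7 and O8 left free; the chiral ligand is meant to reinforce this face even though the CH2-terminated allyl can equilibrate by π–σ–π, and its matched enantiomer must be confirmed in the first run; the closest known reaction type is the Trost palladium/borane asymmetric 1,2-addition of alcohols, phthalimide or carbonate to vinyl epoxides, with carboxylic acids so far giving mainly 1,4-adducts.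

Step 8
Reactants: 11 diol ester
Product: 12 (2S,3S)-4-methyl-1,2-bis[(triethylsilyl)oxy]pent-4-en-3-yl (2S,3S)-2,3-dimethyloxirane-2-carboxylate
Conditions: Et3SiOTf (2.3 equiv), 2,6-lutidine, CH2Cl2, −78 °C
Reagents that add atoms: triethylsilyl trifluoromethanesulfonate, CC[Si](CC)(CC)OS(=O)(=O)C(F)(F)F
Why: Silyl ether formation at both hydroxyls; fast at −78 °C with a non-nucleophilic base, so the C9 ester does not migrate to O8.

Step 9
Reactants: 12 bis(triethylsilyl) ether
Product: 13 (2R,3S)-4-methyl-1-oxo-2-[(triethylsilyl)oxy]pent-4-en-3-yl (2S,3S)-2,3-dimethyloxirane-2-carboxylate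
Conditions: (COCl)2, DMSO, CH2Cl2, −78 → −40 °C; Et3N, −78 → −30 °C; cold pH 7 quench
Reagents that add atoms: none
Why: Swern conditions cleave and oxidise the primary triethylsilyl ether directly while the secondary one survives; the cold amine stage limits β-elimination of the C9 ester and epimerisation at C8.

Step 10
Reactants: 13 aldehyde; 14 methyl propiolate
Product: 16 methyl (4S,5S)-5-(epoxyangeloyloxy)-3-hydroxy-6-methyl-2-methylidene-4-(triethylsilyloxy)hept-6-enoate (C3 epimers), via vinylalane 15 (not isolated)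
Conditions: 14, iBu2AlH, N-methylmorpholine N-oxide, THF, 0 °C; then 13, 0 °C → rt
Reagents that add atoms: none
Why: Vinylalumination (the aluminium route to Morita–Baylis–Hillman adducts): hydroalumination of the propiolate gives an α-alanyl acrylate that adds 1,2 to the aldehyde without amine base, so the β-acyloxy aldehyde is not exposed to elimination; the new carbinol centre is lost in step 11.

Step 11
Reactants: 16 hydroxy acrylate
Product: 17 methyl (2Z,4S,5S)-2-(bromomethyl)-5-(epoxyangeloyloxy)-6-methyl-4-(triethylsilyloxy)hepta-2,6-dienoate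
Conditions: NBS, Me2S, CH2Cl2, 0 °C → rt
Reagents that add atoms: N-bromosuccinimide, O=C1CCC(=O)N1Br
Why: Corey–Kim-type activation of the allylic alcohol and SN2′ attack of bromide give the conjugated (2Z)-2-(bromomethyl)enoate, the thermodynamically preferred isomer.

Step 12
Reactants: 18 4-methylfuran-2(5H)-one
Product: 19 4-methyl-2,5-dihydrofuran-2-ol
Conditions: iBu2AlH (1.05 equiv), CH2Cl2, −78 °C; Rochelle salt work-up; used crude
Reagents that add atoms: none
Why: Partial DIBAL-H reduction of the lactone to the lactol; the ring holds the future C4=C5 olefin in the Z geometry and the lactol is a (Z)-4-hydroxy-3-methylbut-2-enal equivalent.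

Step 13
Reactants: 17 allylic bromide; 19 lactol
Product: 21 cis-fused methylene lactone alcohol (6S,7S,8S,9S; germacrane numbering), via hydroxy ester 20 (not isolated)
Conditions: In powder (1.5 equiv), 19 (1.5 equiv), THF/H2O 3:1, rt; then PPTS (cat.), CH2Cl2, rt → 40 °C
Reagents that add atoms: none
Why: Indium Barbier allylation through a Zimmerman–Traxler chair, in which the (Z)-γ-substituted allylindium gives the syn adduct (hence the cis-lactone) and, with H8 held in the olefin plane by A(1,3) strain, the aldehyde adds anti to the C9 branch, setting C6 and C7 from C8; acid-catalysed lactonisation then forms the C6–O bond.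

Step 14
Reactants: 21 lactone alcohol
Product: 22 Z-enal (C3 aldehyde)
Conditions: Dess–Martin periodinane, NaHCO3, CH2Cl2, 0 °C
Reagents that add atoms: none
Why: Buffered Dess–Martin oxidation of the primary allylic alcohol gives the Z-enal without Z/E isomerisation; it is used at once.

Step 15
Reactants: 22 Z-enal
Product: 23 (3S)-homoallylic alcohol
Conditions: (−)-Ipc2B(allyl) (dIpc reagent, from (+)-α-pinene; 1.5 equiv), Et2O, −78 °C; ethanolamine work-up
Reagents that add atoms: (−)-B-allyldiisopinocampheylborane, C=CCB([C@@H]1C[C@@H]2C[C@H]([C@H]1C)C2(C)C)[C@@H]1C[C@@H]2C[C@H]([C@H]1C)C2(C)C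
Why: Brown asymmetric allylboration; the reagent from (+)-α-pinene attacks the Si face of the aldehyde and sets 3S under reagent control, and the non-oxidative work-up spares the methylene lactone.

Step 16
Reactants: 23 homoallylic alcohol
Product: 24 (3S)-acetate diene
Conditions: Ac2O, pyridine, DMAP (cat.), CH2Cl2, 0 °C
Reagents that add atoms: acetic anhydride, CC(=O)OC(C)=O
Why: Acetylation of the only free hydroxyl (DMAP-catalysed acylation).

Step 17
Reactants: 24 acetate diene
Product: 25 8-O-triethylsilyl germacranolide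
Conditions: second-generation Hoveyda–Grubbs catalyst (15 mol%), 1,4-benzoquinone (30 mol%), toluene (1 mM), 80 °C
Reagents that add atoms: none
Why: Ring-closing metathesis between the terminal vinyl group and the isopropenyl group forms C1=C10 and the ten-membered ring; ring strain in a cyclodeca-1,5-diene that already holds a Z-olefin and a cis-lactone should favour the Z-trisubstituted olefin.

Step 18
Reactants: 25 silyl ether
Product: 26 target CNP0137407.11
Conditions: HF·pyridine, pyridine, THF, 0 °C → rt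
Reagents that add atoms: none
Why: Buffered fluoride desilylation frees the C8 hydroxyl without touching the epoxide, the esters or the methylene lactone; no stereocentre changes (C7 becomes R only through CIP ranking).

## Compound list

1 | angelic acid, (2Z)-2-methylbut-2-enoic acid | C/C=C(/C)C(=O)O | starting material
2 | (2Z)-2-methylbut-2-en-1-ol | C/C=C(/C)CO | intermediate
3 | [(2R,3S)-2,3-dimethyloxiran-2-yl]methanol | OC[C@@]1(C)O[C@H]1C | intermediate
4 | (2S,3S)-2,3-dimethyloxirane-2-carbaldehyde (not isolated) | O=C[C@@]1(C)O[C@H]1C | intermediate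
5 | (2S,3S)-2,3-dimethyloxirane-2-carboxylic acid (epoxyangelic acid) | OC(=O)[C@@]1(C)O[C@H]1C | intermediate
6 | methacrolein | CC(=C)C=O | starting material
7 | ethyl (triphenylphosphoranylidene)acetate | CCOC(=O)C=P(c1ccccc1)(c1ccccc1)c1ccccc1 | starting material
8 | ethyl (2E)-4-methylpenta-2,4-dienoate | CCOC(=O)/C=C/C(C)=C | intermediate
9 | (2E)-4-methylpenta-2,4-dien-1-ol | OC/C=C/C(C)=C | intermediate
10 | [(2S,3S)-3-(prop-1-en-2-yl)oxiran-2-yl]methanol | C=C(C)[C@@H]1O[C@H]1CO | intermediate
11 | (2S,3S)-1,2-dihydroxy-4-methylpent-4-en-3-yl (2S,3S)-2,3-dimethyloxirane-2-carboxylate | C=C(C)[C@H](OC(=O)[C@@]1(C)O[C@H]1C)[C@@H](O)CO | intermediate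
12 | (2S,3S)-4-methyl-1,2-bis[(triethylsilyl)oxy]pent-4-en-3-yl (2S,3S)-2,3-dimethyloxirane-2-carboxylate | C=C(C)[C@H](OC(=O)[C@@]1(C)O[C@H]1C)[C@@H](O[Si](CC)(CC)CC)CO[Si](CC)(CC)CC | intermediate
13 | (2R,3S)-4-methyl-1-oxo-2-[(triethylsilyl)oxy]pent-4-en-3-yl (2S,3S)-2,3-dimethyloxirane-2-carboxylate | C=C(C)[C@H](OC(=O)[C@@]1(C)O[C@H]1C)[C@@H](O[Si](CC)(CC)CC)C=O | intermediate
14 | methyl propiolate | C#CC(=O)OC | starting material
15 | methyl 2-(diisobutylalumanyl)prop-2-enoate (not isolated) | C=C(C(=O)OC)[Al](CC(C)C)CC(C)C | intermediate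
16 | methyl (4S,5S)-5-{[(2S,3S)-2,3-dimethyloxirane-2-carbonyl]oxy}-3-hydroxy-6-methyl-2-methylidene-4-[(triethylsilyl)oxy]hept-6-enoate (C3 epimers) | C=C(C)[C@H](OC(=O)[C@@]1(C)O[C@H]1C)[C@@H](O[Si](CC)(CC)CC)C(O)C(=C)C(=O)OC | intermediate
17 | methyl (2Z,4S,5S)-2-(bromomethyl)-5-{[(2S,3S)-2,3-dimethyloxirane-2-carbonyl]oxy}-6-methyl-4-[(triethylsilyl)oxy]hepta-2,6-dienoate | C=C(C)[C@H](OC(=O)[C@@]1(C)O[C@H]1C)[C@@H](O[Si](CC)(CC)CC)/C=C(\CBr)C(=O)OC | intermediate
18 | 4-methylfuran-2(5H)-one | CC1=CC(=O)OC1 | starting material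
19 | 4-methyl-2,5-dihydrofuran-2-ol (racemic hemiacetal) | CC1=CC(O)OC1 | intermediate
20 | methyl (3S,4S,5Z)-3-[(1S,2S)-2-{[(2S,3S)-2,3-dimethyloxirane-2-carbonyl]oxy}-3-methyl-1-[(triethylsilyl)oxy]but-3-en-1-yl]-4,7-dihydroxy-6-methyl-2-methylidenehept-5-enoate (not isolated) | C=C(C(=O)OC)[C@@H]([C@@H](O)/C=C(/C)CO)[C@H](O[Si](CC)(CC)CC)[C@@H](OC(=O)[C@@]1(C)O[C@H]1C)C(C)=C | intermediate
21 | (4S,5S)-4-[(1S,2S)-2-{[(2S,3S)-2,3-dimethyloxirane-2-carbonyl]oxy}-3-methyl-1-[(triethylsilyl)oxy]but-3-en-1-yl]-5-[(1Z)-3-hydroxy-2-methylprop-1-en-1-yl]-3-methylideneoxolan-2-one | C=C1C(=O)O[C@@H](/C=C(/C)CO)[C@H]1[C@H](O[Si](CC)(CC)CC)[C@@H](OC(=O)[C@@]2(C)O[C@H]2C)C(C)=C | intermediate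
22 | (4S,5S)-4-[(1S,2S)-2-{[(2S,3S)-2,3-dimethyloxirane-2-carbonyl]oxy}-3-methyl-1-[(triethylsilyl)oxy]but-3-en-1-yl]-5-[(1Z)-2-methyl-3-oxoprop-1-en-1-yl]-3-methylideneoxolan-2-one | C=C1C(=O)O[C@@H](/C=C(/C)C=O)[C@H]1[C@H](O[Si](CC)(CC)CC)[C@@H](OC(=O)[C@@]2(C)O[C@H]2C)C(C)=C | intermediate
23 | (4S,5S)-4-[(1S,2S)-2-{[(2S,3S)-2,3-dimethyloxirane-2-carbonyl]oxy}-3-methyl-1-[(triethylsilyl)oxy]but-3-en-1-yl]-5-[(1Z,3S)-3-hydroxy-2-methylhexa-1,5-dien-1-yl]-3-methylideneoxolan-2-one | C=C1C(=O)O[C@@H](/C=C(/C)[C@@H](O)CC=C)[C@H]1[C@H](O[Si](CC)(CC)CC)[C@@H](OC(=O)[C@@]2(C)O[C@H]2C)C(C)=C | intermediate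
24 | (4S,5S)-5-[(1Z,3S)-3-(acetyloxy)-2-methylhexa-1,5-dien-1-yl]-4-[(1S,2S)-2-{[(2S,3S)-2,3-dimethyloxirane-2-carbonyl]oxy}-3-methyl-1-[(triethylsilyl)oxy]but-3-en-1-yl]-3-methylideneoxolan-2-one | C=C1C(=O)O[C@@H](/C=C(/C)[C@@H](OC(C)=O)CC=C)[C@H]1[C@H](O[Si](CC)(CC)CC)[C@@H](OC(=O)[C@@]2(C)O[C@H]2C)C(C)=C | intermediate
25 | (3S,6S,7S,8S,9S)-3-acetoxy-9-{[(2S,3S)-2,3-dimethyloxirane-2-carbonyl]oxy}-8-[(triethylsilyl)oxy]germacra-1(10)Z,4Z,11(13)-trien-6,12-olide | C=C1C(=O)O[C@H]2/C=C(/C)[C@@H](OC(C)=O)C/C=C(/C)[C@H](OC(=O)[C@@]3(C)O[C@H]3C)[C@@H](O[Si](CC)(CC)CC)[C@@H]12 | intermediate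
26 | CNP0137407.11, (3S,6S,7R,8S,9S)-3-acetoxy-9-{[(2S,3S)-2,3-dimethyloxirane-2-carbonyl]oxy}-8-hydroxygermacra-1(10)Z,4Z,11(13)-trien-6,12-olide | C=C1C(=O)O[C@H]2/C=C(/C)[C@@H](OC(C)=O)C/C=C(/C)[C@H](OC(=O)[C@@]3(C)O[C@H]3C)[C@@H](O)[C@@H]12 | target

## Step count and risks

Total step count: 18. Longest linear sequence: 14 steps (steps 4–11 and 13–18 from methacrolein; the same length from angelic acid through steps 1–3, 7–11 and 13–18).

**Steps most likely to fail**

1. **Step 7, the new palladium-catalysed 1,2-acyloxylation.** The risks are 1,4-attack at the CH2 terminus, loss of the C9 configuration through π–σ–π exchange, a wrong match of ligand and substrate, and acyl migration in 11. The fallback uses known chemistry, sets out from methacrolein 6 and comes back at diol ester 11. Ando olefination of 6 (ethyl 2-(diphenoxyphosphoryl)acetate, NaH, THF, −78 °C) gives ethyl (2Z)-4-methylpenta-2,4-dienoate F1. Reduction with iBu2AlH gives (2Z)-4-methylpenta-2,4-dien-1-ol F2. Sharpless epoxidation (Ti(OiPr)4, L-(+)-diisopropyl tartrate, tBuOOH, −20 °C) gives the cis-epoxy alcohol [(2S,3R)-3-(prop-1-en-2-yl)oxiran-2-yl]methanol F3. Opening of F3 with acid 5 and Ti(OiPr)4 (1.5 equiv, CH2Cl2, rt) occurs at the allylic C3 position by SN2 with inversion and gives 11. The cost is a lower enantiomeric excess in the epoxidation of the Z-allylic alcohol.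

2. **Step 13, the indium Barbier union.** The risks are the facial selectivity at C7, sluggish reaction of the lactol, and 1,4-elimination of the silyloxy group from the allylindium. The fallback sets out from bromide 17 (with lactol 19) and comes back at lactone alcohol 21. Borylation of 17 (B2pin2, Pd2(dba)3 cat., toluene, 50 °C) gives the allylboronate methyl (2E,4S,5S)-5-(epoxyangeloyloxy)-6-methyl-2-[(4,4,5,5-tetramethyl-1,3,2-dioxaborolan-2-yl)methyl]-4-(triethylsilyloxy)hepta-2,6-dienoate F4, which has the same olefin geometry as 17. Allylboration of 19 with F4, thermal or catalysed by Sc(OTf)3, runs through a closed chair in which the γ-substituent cis to the boron-bearing carbon again gives the syn adduct 20, and PPTS closes it to 21. A chiral phosphoric acid can replace Sc(OTf)3 if the C7 face needs catalyst control.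

3. **Step 17, the ring-closing metathesis.** The risks are the hindered isopropenyl group flanked by the C9 ester and the C8 silyl ether, competing closure onto the C13 methylene, and oligomerisation. The fallback sets out from acetate 24 and comes back at target 26, changing the substrate and the order of events. HF·pyridine first gives the free C8 alcohol, 8-O-desilyl 24 F5. Metathesis is then run on F5 (second-generation Hoveyda–Grubbs catalyst, toluene, 80 °C, 1 mM), where the triethylsilyl bulk next to the isopropenyl group is gone and the C8 hydroxyl can hydrogen-bond to the C9 ester carbonyl; ring closure becomes the last step and gives 26 directly. This is the weakest of the three fallbacks because it keeps the same bond construction.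

Further compounds
F1 | step 7 | ethyl (2Z)-4-methylpenta-2,4-dienoate | CCOC(=O)/C=C\C(C)=C
F2 | step 7 | (2Z)-4-methylpenta-2,4-dien-1-ol | OC/C=C\C(C)=C
F3 | step 7 | [(2S,3R)-3-(prop-1-en-2-yl)oxiran-2-yl]methanol | C=C(C)[C@H]1O[C@H]1CO
F4 | step 13 | methyl (2E,4S,5S)-5-{[(2S,3S)-2,3-dimethyloxirane-2-carbonyl]oxy}-6-methyl-2-[(4,4,5,5-tetramethyl-1,3,2-dioxaborolan-2-yl)methyl]-4-[(triethylsilyl)oxy]hepta-2,6-dienoate | C=C(C)[C@H](OC(=O)[C@@]1(C)O[C@H]1C)[C@@H](O[Si](CC)(CC)CC)/C=C(\CB1OC(C)(C)C(C)(C)O1)C(=O)OC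
F5 | step 17 | 8-O-desilyl 24, (4R,5S)-5-[(1Z,3S)-3-(acetyloxy)-2-methylhexa-1,5-dien-1-yl]-4-[(1S,2S)-2-{[(2S,3S)-2,3-dimethyloxirane-2-carbonyl]oxy}-1-hydroxy-3-methylbut-3-en-1-yl]-3-methylideneoxolan-2-one | C=C1C(=O)O[C@@H](/C=C(/C)[C@@H](OC(C)=O)CC=C)[C@H]1[C@H](O)[C@@H](OC(=O)[C@@]2(C)O[C@H]2C)C(C)=C
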